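**Retrosynthetic overview**

- The target is a 2,4-trans 2-aryl-4-alkylchroman (pyran ring O1–C2–C3–C4–C4a–C8a fused to the phloroglucinol-type ring A) with an 8-cinnamoyl group. The chalcone is unveiled last from an 8-acetyl group by aldol addition and dehydration, followed by global desilylation.
- Enabling feature: C4 is benzylic to ring A and ortho to the oxygen on C8a, so O=C8a–C4a=C4 is a latent ortho-quinone methide. C2 is benzylic to a para-oxygenated phenyl ring, so C2=C3 is a latent 4-hydroxystyrene and C2 is a quinone-methide-type cation that the C8a oxygen can capture reversibly.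
- Key disconnection: the pyran ring is opened to an ortho-quinone methide (from a 2-hydroxybenzyl alcohol) and a 4-silyloxystyrene. One chiral-acid-catalysed operation forms C3–C4 and then closes the ring at O1–C2, setting C4 (catalyst) and C2 (thermodynamic trans).
- The 2-hydroxybenzyl alcohol comes from an ortho-specific, boron-templated condensation of a 4-O-silylated acetophenone with a (3R)-3-silyloxy aldehyde. The aldehyde comes from a Keck allylation (carbinol centre) and ozonolysis.
- Ring order: ring A and the three hydroxyphenyl rings are purchased; the pyran ring is the only ring formed (step 8).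

Key step: step 8

Remark: compounds 8, 12 and 16 are taken as commercially available; TBS = tert-butyldimethylsilyl, TBSO = its ether. Silylation of the side-chain oxygen changes the CIP label at C4 from S (target 20, F2, F4) to R (compounds 14, 15, 17–19) without any change of geometry.

**Route**

Step 1
Reactants: 1 methyl 3-(4-hydroxyphenyl)propanoate
Product: 2 methyl 3-[4-(tert-butyldimethylsilyloxy)phenyl]propanoate
Conditions: TBSCl, imidazole, DMF, 25 °C
Reagents that add atoms: tert-butyldimethylsilyl chloride, CC(C)(C)[Si](C)(C)Cl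
Why: Silyl ether formation masks the acidic phenol for the hydride and Lewis acid steps and creates no stereocentre.

Step 2
Reactants: 2 methyl 3-[4-(tert-butyldimethylsilyloxy)phenyl]propanoate
Product: 3 3-[4-(tert-butyldimethylsilyloxy)phenyl]propanal
Conditions: iBu2AlH, CH2Cl2, −78 °C
Reagents that add atoms: none
Why: Partial reduction of the ester by the aluminium hydride at −78 °C stops at the aldehyde through a stable tetrahedral aluminate, and no stereocentre is formed.

Step 3
Reactants: 3 3-[4-(tert-butyldimethylsilyloxy)phenyl]propanal; 4 allyltributylstannane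
Product: 5 (3R)-1-[4-(tert-butyldimethylsilyloxy)phenyl]hex-5-en-3-ol
Conditions: (S)-BINOL (10 mol %), Ti(OiPr)4 (10 mol %), 4 Å MS, CH2Cl2, −20 °C; aq KF
Reagents that add atoms: none
Why: Keck asymmetric allylation, in which the (S)-BINOL titanate delivers the allyl group of 4 to one face of the aldehyde, sets the carbinol centre as R by reagent control because allyl outranks the arylethyl chain.

Step 4
Reactants: 5 (3R)-1-[4-(tert-butyldimethylsilyloxy)phenyl]hex-5-en-3-ol
Product: 6 (3R)-3-(tert-butyldimethylsilyloxy)-1-[4-(tert-butyldimethylsilyloxy)phenyl]hex-5-ene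
Conditions: TBSCl, imidazole, DMF, 40 °C
Reagents that add atoms: tert-butyldimethylsilyl chloride, CC(C)(C)[Si](C)(C)Cl
Why: Silyl ether formation turns the secondary alcohol into a poor leaving group for the later acidic steps and leaves the stereocentre untouched.

Step 5
Reactants: 6 (3R)-3-(tert-butyldimethylsilyloxy)-1-[4-(tert-butyldimethylsilyloxy)phenyl]hex-5-ene
Product: 7 (3R)-3-(tert-butyldimethylsilyloxy)-5-[4-(tert-butyldimethylsilyloxy)phenyl]pentanal
Conditions: O3, CH2Cl2, −78 °C; PPh3, −78 → 25 °C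
Reagents that add atoms: ozone, [O-][O+]=O
Why: Ozonolysis with reductive work-up cleaves the terminal alkene to the aldehyde whose carbon becomes C4, and the silyloxy stereocentre one carbon away cannot epimerise.

Step 6
Reactants: 8 1-(2,4-dihydroxy-6-methoxyphenyl)ethanone
Product: 9 1-[4-(tert-butyldimethylsilyloxy)-2-hydroxy-6-methoxyphenyl]ethanone
Conditions: TBSCl (1.05 equiv), imidazole, CH2Cl2, 0 °C
Reagents that add atoms: tert-butyldimethylsilyl chloride, CC(C)(C)[Si](C)(C)Cl
Why: Selective silylation of the phenol para to the acetyl group, the ortho phenol being held in a hydrogen bond to the carbonyl oxygen, leaves free only the oxygen that will become O1.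

Step 7
Reactants: 9 1-[4-(tert-butyldimethylsilyloxy)-2-hydroxy-6-methoxyphenyl]ethanone; 7 (3R)-3-(tert-butyldimethylsilyloxy)-5-[4-(tert-butyldimethylsilyloxy)phenyl]pentanal
Product: 11 1-[4-(TBSO)-2-hydroxy-3-[(3R)-1-hydroxy-3-(TBSO)-5-(4-TBSO-phenyl)pentyl]-6-methoxyphenyl]ethanone (both epimers at the benzylic carbinol), via benzodioxaborin 10 (not isolated)
Conditions: PhB(OH)2, EtCO2H (cat.), toluene, reflux (Dean–Stark); then HN(CH2CH2OH)2, THF, 25 °C
Reagents that add atoms: none
Why: Boron-templated ortho-specific hydroxyalkylation of a phenol with an aldehyde (phenylboronic acid condensation to a 1,3,2-benzodioxaborin, then transesterification) forms the ring A–C4 bond at the only free ortho carbon, and the new benzylic centre is a mixture that step 8 erases.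

Step 8
Reactants: 11 1-[4-(TBSO)-2-hydroxy-3-[(3R)-1-hydroxy-3-(TBSO)-5-(4-TBSO-phenyl)pentyl]-6-methoxyphenyl]ethanone; 12 4-(tert-butyldimethylsilyloxy)styrene
Product: 15 1-[(2R,4R)-5-(TBSO)-2-(4-TBSO-phenyl)-4-[(2R)-2-(TBSO)-4-(4-TBSO-phenyl)butyl]-7-methoxy-3,4-dihydro-2H-chromen-8-yl]ethanone (2,4-trans), via ortho-quinone methide 13 (not isolated), via zwitterion 14 (not isolated)
Conditions: the appropriate enantiomer of 3,3'-bis(2,4,6-triisopropylphenyl)-BINOL N-triflylphosphoramide (10 mol %), 12 (3 equiv), 4 Å MS, toluene, −40 → 25 °C (aged at 25 °C until C2 has equilibrated)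
Reagents that add atoms: none
Why: The acid dehydrates 11 to ortho-quinone methide 13, held by hydrogen bonds from the catalyst to the C8a carbonyl and the neighbouring acetyl oxygen; the terminal carbon of styrene 12 adds to C4 to give the catalyst-paired O-silyl para-quinone methide oxonium 14, and the ring A oxygen then closes on C2 in an asynchronous, formal hetero-Diels–Alder [4+2] process. The closest known reaction type is the chiral Brønsted acid catalysed [4+2] cycloaddition of ortho-quinone methides, released from 2-hydroxybenzyl alcohols, with styrenes to give 2-arylchromans. The pyran ring closes 6-exo-trig by oxa-1,6-addition of O1 to the quinone methide carbon C2 after the C3–C4 bond has formed. C4 is set in the C3–C4 bond formation by the chiral pocket of the catalyst (reagent control, with the catalyst antipode chosen for the required face and the silyloxy centre two carbons from C4 expected to weigh little), whereas C2 is set under thermodynamic control because O1–C2 ionises reversibly under the acid and the 2,4-trans isomer, with the 2-aryl group equatorial and the C4 chain pseudoaxial away from the peri C5 silyloxy group, is the more stable one. The step needs closure through the oxygen next to the acetyl group and not through the C5 oxygen, which the silyl ether on C5 secures. It also needs C–C bond formation at the styrene terminus, which the para-silyloxy group secures by stabilising the C2 cation, and the acetyl group in place of the chalcone keeps an enone and a flavanone-forming phenol out of the step.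

Step 9
Reactants: 15 1-[(2R,4R)-5-(TBSO)-2-(4-TBSO-phenyl)-4-[(2R)-2-(TBSO)-4-(4-TBSO-phenyl)butyl]-7-methoxy-3,4-dihydro-2H-chromen-8-yl]ethanone; 16 4-(tert-butyldimethylsilyloxy)benzaldehyde
Product: 17 3-hydroxy-1-[(2R,4R)-5-(TBSO)-2-(4-TBSO-phenyl)-4-[(2R)-2-(TBSO)-4-(4-TBSO-phenyl)butyl]-7-methoxy-3,4-dihydro-2H-chromen-8-yl]-3-(4-TBSO-phenyl)propan-1-one (both epimers at the new carbinol)
Conditions: LiN(SiMe3)2, THF, −78 °C; then 16; aq NH4Cl
Reagents that add atoms: none
Why: Directed aldol addition of the kinetic lithium enolate of the methyl ketone to aldehyde 16 builds the chalcone carbon skeleton without exposing the aryl silyl ethers to hydroxide, and the new carbinol centre (a mixture) is removed in step 10.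

Step 10
Reactants: 17 3-hydroxy-1-[(2R,4R)-5-(TBSO)-2-(4-TBSO-phenyl)-4-[(2R)-2-(TBSO)-4-(4-TBSO-phenyl)butyl]-7-methoxy-3,4-dihydro-2H-chromen-8-yl]-3-(4-TBSO-phenyl)propan-1-one
Product: 19 (2E)-1-[(2R,4R)-5-(TBSO)-2-(4-TBSO-phenyl)-4-[(2R)-2-(TBSO)-4-(4-TBSO-phenyl)butyl]-7-methoxy-3,4-dihydro-2H-chromen-8-yl]-3-(4-TBSO-phenyl)prop-2-en-1-one, via mesylate 18 (not isolated)
Conditions: MsCl, Et3N (excess), CH2Cl2, 0 → 25 °C
Reagents that add atoms: none
Why: Mesylation and E1cB elimination complete the aldol condensation and give the conjugated E enone, the favoured geometry, with the ring stereocentres untouched.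

Step 11
Reactants: 19 (2E)-1-[(2R,4R)-5-(TBSO)-2-(4-TBSO-phenyl)-4-[(2R)-2-(TBSO)-4-(4-TBSO-phenyl)butyl]-7-methoxy-3,4-dihydro-2H-chromen-8-yl]-3-(4-TBSO-phenyl)prop-2-en-1-one
Product: 20 (2E)-1-[(2R,4S)-5-hydroxy-4-[(2R)-2-hydroxy-4-(4-hydroxyphenyl)butyl]-2-(4-hydroxyphenyl)-7-methoxy-3,4-dihydro-2H-chromen-8-yl]-3-(4-hydroxyphenyl)prop-2-en-1-one (CNP0102599.2)
Conditions: HF·pyridine, pyridine, THF, 0 → 25 °C
Reagents that add atoms: none
Why: Fluoride-mediated cleavage of the four aryl and one alkyl silyl ethers under buffered conditions should release the target without ionising the O1–C2 bond, so the three stereocentres are retained.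

**Compound list**

1 | methyl 3-(4-hydroxyphenyl)propanoate | COC(=O)CCc1ccc(O)cc1 | starting material
2 | methyl 3-[4-(tert-butyldimethylsilyloxy)phenyl]propanoate | COC(=O)CCc1ccc(O[Si](C)(C)C(C)(C)C)cc1 | intermediate
3 | 3-[4-(tert-butyldimethylsilyloxy)phenyl]propanal | O=CCCc1ccc(O[Si](C)(C)C(C)(C)C)cc1 | intermediate
4 | allyltributylstannane | C=CC[Sn](CCCC)(CCCC)CCCC | starting material
5 | (3R)-1-[4-(tert-butyldimethylsilyloxy)phenyl]hex-5-en-3-ol | C=CC[C@H](O)CCc1ccc(O[Si](C)(C)C(C)(C)C)cc1 | intermediate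
6 | (3R)-3-(tert-butyldimethylsilyloxy)-1-[4-(tert-butyldimethylsilyloxy)phenyl]hex-5-ene | C=CC[C@H](O[Si](C)(C)C(C)(C)C)CCc1ccc(O[Si](C)(C)C(C)(C)C)cc1 | intermediate
7 | (3R)-3-(tert-butyldimethylsilyloxy)-5-[4-(tert-butyldimethylsilyloxy)phenyl]pentanal | O=CC[C@H](O[Si](C)(C)C(C)(C)C)CCc1ccc(O[Si](C)(C)C(C)(C)C)cc1 | intermediate
8 | 1-(2,4-dihydroxy-6-methoxyphenyl)ethanone | CC(=O)c1c(O)cc(O)cc1OC | starting material
9 | 1-[4-(tert-butyldimethylsilyloxy)-2-hydroxy-6-methoxyphenyl]ethanone | CC(=O)c1c(O)cc(O[Si](C)(C)C(C)(C)C)cc1OC | intermediate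
10 | 1-[5-(TBSO)-7-methoxy-2-phenyl-4-[(2R)-2-(TBSO)-4-(4-TBSO-phenyl)butyl]-4H-1,3,2-benzodioxaborin-8-yl]ethanone (both C4 epimers) | CC(=O)c1c2OB(c3ccccc3)OC(C[C@H](O[Si](C)(C)C(C)(C)C)CCc3ccc(O[Si](C)(C)C(C)(C)C)cc3)c2c(O[Si](C)(C)C(C)(C)C)cc1OC | intermediate
11 | 1-[4-(TBSO)-2-hydroxy-3-[(3R)-1-hydroxy-3-(TBSO)-5-(4-TBSO-phenyl)pentyl]-6-methoxyphenyl]ethanone (both benzylic epimers) | CC(=O)c1c(O)c(C(O)C[C@H](O[Si](C)(C)C(C)(C)C)CCc2ccc(O[Si](C)(C)C(C)(C)C)cc2)c(O[Si](C)(C)C(C)(C)C)cc1OC | intermediate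
12 | 4-(tert-butyldimethylsilyloxy)styrene | C=Cc1ccc(O[Si](C)(C)C(C)(C)C)cc1 | starting material
13 | ortho-quinone methide: 2-acetyl-5-(TBSO)-3-methoxy-6-[(3R)-3-(TBSO)-5-(4-TBSO-phenyl)pentylidene]cyclohexa-2,4-dien-1-one | CC(=O)C1=C(OC)C=C(O[Si](C)(C)C(C)(C)C)C(=CC[C@H](O[Si](C)(C)C(C)(C)C)CCc2ccc(O[Si](C)(C)C(C)(C)C)cc2)C1=O | intermediate
14 | zwitterion: ring A phenoxide with C4 (R) bonded to C3, whose C2 is the exocyclic carbon of an O-silyl para-quinone methide oxonium | CC(=O)c1c([O-])c([C@H](CC=C2C=CC(=[O+][Si](C)(C)C(C)(C)C)C=C2)C[C@H](O[Si](C)(C)C(C)(C)C)CCc2ccc(O[Si](C)(C)C(C)(C)C)cc2)c(O[Si](C)(C)C(C)(C)C)cc1OC | intermediate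
15 | 1-[(2R,4R)-5-(TBSO)-2-(4-TBSO-phenyl)-4-[(2R)-2-(TBSO)-4-(4-TBSO-phenyl)butyl]-7-methoxy-3,4-dihydro-2H-chromen-8-yl]ethanone | COc1cc(O[Si](C)(C)C(C)(C)C)c2c(c1C(C)=O)O[C@@H](c1ccc(O[Si](C)(C)C(C)(C)C)cc1)C[C@@H]2C[C@H](O[Si](C)(C)C(C)(C)C)CCc1ccc(O[Si](C)(C)C(C)(C)C)cc1 | intermediate
16 | 4-(tert-butyldimethylsilyloxy)benzaldehyde | O=Cc1ccc(O[Si](C)(C)C(C)(C)C)cc1 | starting material
17 | aldol adduct of 15 and 16 (β-hydroxy ketone, both carbinol epimers) | COc1cc(O[Si](C)(C)C(C)(C)C)c2c(c1C(=O)CC(O)c1ccc(O[Si](C)(C)C(C)(C)C)cc1)O[C@@H](c1ccc(O[Si](C)(C)C(C)(C)C)cc1)C[C@@H]2C[C@H](O[Si](C)(C)C(C)(C)C)CCc1ccc(O[Si](C)(C)C(C)(C)C)cc1 | intermediate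
18 | methanesulfonate of 17 | COc1cc(O[Si](C)(C)C(C)(C)C)c2c(c1C(=O)CC(OS(C)(=O)=O)c1ccc(O[Si](C)(C)C(C)(C)C)cc1)O[C@@H](c1ccc(O[Si](C)(C)C(C)(C)C)cc1)C[C@@H]2C[C@H](O[Si](C)(C)C(C)(C)C)CCc1ccc(O[Si](C)(C)C(C)(C)C)cc1 | intermediate
19 | penta-O-TBS ether of the target (E-chalcone) | COc1cc(O[Si](C)(C)C(C)(C)C)c2c(c1C(=O)/C=C/c1ccc(O[Si](C)(C)C(C)(C)C)cc1)O[C@@H](c1ccc(O[Si](C)(C)C(C)(C)C)cc1)C[C@@H]2C[C@H](O[Si](C)(C)C(C)(C)C)CCc1ccc(O[Si](C)(C)C(C)(C)C)cc1 | intermediate
20 | (2E)-1-[(2R,4S)-5-hydroxy-4-[(2R)-2-hydroxy-4-(4-hydroxyphenyl)butyl]-2-(4-hydroxyphenyl)-7-methoxy-3,4-dihydro-2H-chromen-8-yl]-3-(4-hydroxyphenyl)prop-2-en-1-one | COc1cc(O)c2c(c1C(=O)/C=C/c1ccc(O)cc1)O[C@@H](c1ccc(O)cc1)C[C@@H]2C[C@H](O)CCc1ccc(O)cc1 | target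

**Step count and risks**

Total step count: 11. Longest linear sequence: 10 steps (steps 1–5 and 7–11; step 6 runs in parallel).

Steps most likely to fail, riskiest first:

Step 8. The process at risk is facial selection at C4: catalyst control may be eroded by the nearby silyloxy centre, and the ortho-quinone methide may drain away by tautomerisation to the alkenylphenol and self-condensation before the styrene adds. The fallback replaces catalyst control by substrate control through a temporary ring. It sets out from 5, 9 and 16 and comes back at 15. A tandem Prins cyclisation/Friedel–Crafts arylation (BF3·OEt2, CH2Cl2, −78 → −20 °C) of homoallylic alcohol 5 with aldehyde 16, terminated by phenol 9 at its carbon ortho to the free hydroxyl, should give the all-cis 2,4,6-trisubstituted tetrahydropyran F1. The chair transition state places all three substituents equatorial, so C4 is fixed by the existing carbinol centre. Brief treatment with TsOH in CH2Cl2 at 25 °C ionises the benzylic C–O bond of the temporary ring, and the ring A oxygen recloses on the same carbon to give the 2,4-trans chroman carbinol F2 (the C5 oxygen is silylated, so only O1 can close). TBSCl and imidazole in DMF return 15. An adduct formed at the other free ring carbon of 9 has no ortho hydroxyl, cannot undergo the ring switch, and is removed at that stage.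

Step 7. The process at risk is a slow condensation at the hindered, hydrogen-bonded phenol, during which the acidic reflux eliminates silanol from the β-silyloxy aldehyde or starts an aldol reaction at the acetyl methyl group. The fallback changes the template from a boron ester under acid and heat to a magnesium chelate under aprotic conditions. It sets out from 9 and 7 and comes back at 11. EtMgBr (1 equiv, Et2O/toluene, 0 °C) converts 9 into the bromomagnesium phenolate F3. Aldehyde 7 is then added in toluene at 0 → 25 °C; coordination of the aldehyde to magnesium delivers it to the only free ortho carbon (ortho-specific hydroxyalkylation of magnesium phenolates), and aq NH4Cl releases 11.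

Step 11. The process at risk is slow cleavage of the secondary alkyl silyl ether, which leaves the free para-hydroxyphenyl chroman exposed to HF for a long time, so that O1–C2 ionises and C2 scrambles or migrates to the C5 oxygen. The fallback stages the deprotection by orthogonal lability. It sets out from 19 and comes back at 20. Camphorsulfonic acid (cat.) in MeOH/CH2Cl2 at 0 °C removes only the alkyl silyl ether, since aryl silyl ethers are stable to mild acid and all phenols are still capped, to give the tetra-aryl-silyl chalcone carbinol F4. A short treatment with Bu4NF/AcOH (1:1) in THF at 0 °C then cleaves the four aryl silyl ethers within minutes and gives 20.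

Further compounds
F1 | step 8 | 1-[4-(TBSO)-2-hydroxy-6-methoxy-3-[(2R,4S,6R)-2-(4-TBSO-phenyl)-6-[2-(4-TBSO-phenyl)ethyl]oxan-4-yl]phenyl]ethanone (all-cis tetrahydropyran) | CC(=O)c1c(O)c([C@@H]2C[C@H](c3ccc(O[Si](C)(C)C(C)(C)C)cc3)O[C@H](CCc3ccc(O[Si](C)(C)C(C)(C)C)cc3)C2)c(O[Si](C)(C)C(C)(C)C)cc1OC
F2 | step 8 | 1-[(2R,4S)-5-(TBSO)-2-(4-TBSO-phenyl)-4-[(2R)-2-hydroxy-4-(4-TBSO-phenyl)butyl]-7-methoxy-3,4-dihydro-2H-chromen-8-yl]ethanone | COc1cc(O[Si](C)(C)C(C)(C)C)c2c(c1C(C)=O)O[C@@H](c1ccc(O[Si](C)(C)C(C)(C)C)cc1)C[C@@H]2C[C@H](O)CCc1ccc(O[Si](C)(C)C(C)(C)C)cc1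
F3 | step 7 | bromomagnesium 2-acetyl-5-(tert-butyldimethylsilyloxy)-3-methoxyphenolate | CC(=O)c1c(O[Mg]Br)cc(O[Si](C)(C)C(C)(C)C)cc1OC
F4 | step 11 | (2E)-1-[(2R,4S)-5-(TBSO)-2-(4-TBSO-phenyl)-4-[(2R)-2-hydroxy-4-(4-TBSO-phenyl)butyl]-7-methoxy-3,4-dihydro-2H-chromen-8-yl]-3-(4-TBSO-phenyl)prop-2-en-1-one | COc1cc(O[Si](C)(C)C(C)(C)C)c2c(c1C(=O)/C=C/c1ccc(O[Si](C)(C)C(C)(C)C)cc1)O[C@@H](c1ccc(O[Si](C)(C)C(C)(C)C)cc1)C[C@@H]2C[C@H](O)CCc1ccc(O[Si](C)(C)C(C)(C)C)cc1
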